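The route rests on disconnecting C13–C14 (C1 = lactone carbonyl) in the middle of the unfunctionalised dodecamethylene bridge C9–C20 of the 22-membered lactone ring. Because no substituent or stereocentre lies near this bond, it can be made as an alkene between two terminal vinyl groups. Ring-closing metathesis of the acyclic diene ester 22, which already carries the Z-C2=C3 enoate, the C5 and C8 carbinols (as silyl ethers), the trans C6–C7 oxirane and C21, closes the macrocycle in one operation; site-selective hydrogenation then gives the saturated bridge. Diene 22 comes from a furan-derived enedione by double CBS reduction, Shi epoxidation and Still–Gennari union with an (R)-decenyl phosphonoacetate.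

Key step: step 13

Remark: locants follow the macrolide throughout (C1 lactone carbonyl, C2=C3, C5 and C8 carbinols, C6–C7 oxirane, C9–C20 methylenes, C21 the methyl-bearing carbon); acid 5 is assumed to be purchasable (otherwise one saponification of the commercial methyl ester).

Step 1
Reactants: 1 7-bromohept-1-ene; 2 (R)-2-methyloxirane
Product: 4 (2R)-dec-9-en-2-ol, via hept-6-en-1-ylmagnesium bromide 3 (not isolated)
Conditions: Mg, THF, rt; then CuI (10 mol%), 2, THF, −30 to 0 °C; aqueous NH4Cl
Reagents that add atoms: none
Why: Copper-catalysed Grignard opening of a terminal epoxide is an SN2 attack at the unsubstituted carbon, so the stereocentre of 2 is untouched and becomes C21 with the R configuration.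

Step 2
Reactants: 4 (2R)-dec-9-en-2-ol; 5 [bis(2,2,2-trifluoroethoxy)phosphoryl]acetic acid
Product: 6 (2R)-dec-9-en-2-yl [bis(2,2,2-trifluoroethoxy)phosphoryl]acetate
Conditions: DCC, DMAP (10 mol%), CH2Cl2, 0 °C to rt
Reagents that add atoms: none
Why: Steglich esterification acylates the secondary alcohol at oxygen without breaking the C21–O bond, so the configuration is retained and the Z-selective olefination reagent is built onto the alcohol fragment.

Step 3
Reactants: 7 furan; 8 6-bromohex-1-ene
Product: 10 2-(hex-5-en-1-yl)furan, via furan-2-yllithium 9 (not isolated)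
Conditions: n-BuLi, THF, 0 °C; then 8, DMPU, −78 °C to rt
Reagents that add atoms: none
Why: α-Lithiation of furan followed by SN2 alkylation with a primary bromide gives the 2-alkylfuran, the furan ring being a masked cis-enedione that will supply C5–C8.

Step 4
Reactants: 10 2-(hex-5-en-1-yl)furan; 11 oxirane
Product: 13 2-[5-(hex-5-en-1-yl)furan-2-yl]ethan-1-ol, via [5-(hex-5-en-1-yl)furan-2-yl]lithium 12 (not isolated)
Conditions: n-BuLi, THF, 0 °C to rt; then 11, −78 °C to rt; aqueous NH4Cl
Reagents that add atoms: none
Why: The remaining α-position of the furan is the only acidic site, and the resulting furyllithium opens oxirane (SN2 epoxide opening) to add the two carbons that become C4 and C3.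

Step 5
Reactants: 13 2-[5-(hex-5-en-1-yl)furan-2-yl]ethan-1-ol
Product: 14 2-(hex-5-en-1-yl)-5-{2-[(4-methoxybenzyl)oxy]ethyl}furan
Conditions: NaH, 4-methoxybenzyl chloride, Bu4NI (cat.), THF/DMF, 0 °C to rt
Reagents that add atoms: 4-methoxybenzyl chloride, COc1ccc(CCl)cc1
Why: Williamson etherification masks the primary alcohol, which would otherwise add in conjugate fashion to the enedione made next, as an ether that can later be removed oxidatively in the presence of silyl ethers.

Step 6
Reactants: 14 2-(hex-5-en-1-yl)-5-{2-[(4-methoxybenzyl)oxy]ethyl}furan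
Product: 16 (4E)-1-[(4-methoxybenzyl)oxy]dodeca-4,11-diene-3,6-dione, via (4Z)-enedione 15 (not isolated)
Conditions: NBS, NaHCO3, acetone/H2O (10:1), −20 °C; then pyridine, rt
Reagents that add atoms: water, O
Why: Oxidative ring opening of a 2,5-dialkylfuran (bromonium formation, 2,5-addition of water, loss of HBr) unmasks the cis-enedione, which pyridine isomerises to the more stable trans isomer, the electron-rich furan reacting far faster with NBS than the terminal alkene or the anisyl ring.

Step 7
Reactants: 16 (4E)-1-[(4-methoxybenzyl)oxy]dodeca-4,11-diene-3,6-dione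
Product: 17 (3S,4E,6S)-1-[(4-methoxybenzyl)oxy]dodeca-4,11-diene-3,6-diol
Conditions: (R)-2-methyl-CBS-oxazaborolidine (20 mol%), catecholborane (3 equiv), toluene/CH2Cl2, −78 °C; MeOH, then aqueous NaHCO3
Reagents that add atoms: none
Why: In this Corey–Bakshi–Shibata reduction each carbonyl binds the catalyst with its alkenyl arm as the large group, so the (R)-catalyst delivers hydride to give the S carbinol at both C5 and C8 (the minor enantiomer is drained into the separable diastereomeric diol), while catecholborane at −78 °C should neither hydroborate the terminal alkene nor add in conjugate fashion.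

Step 8
Reactants: 17 (3S,4E,6S)-1-[(4-methoxybenzyl)oxy]dodeca-4,11-diene-3,6-diol
Product: 18 (1S)-1-[(2R,3R)-3-{(1S)-1-hydroxy-3-[(4-methoxybenzyl)oxy]propyl}oxiran-2-yl]hept-6-en-1-ol
Conditions: Shi ketone (1,2:4,5-di-O-isopropylidene-β-D-erythro-2,3-hexodiulo-2,6-pyranose, 30 mol%), Oxone (2KHSO5·KHSO4·K2SO4), K2CO3, Bu4NHSO4, MeCN/dimethoxymethane/aqueous Na2B4O7 buffer (pH 10.5), 0 °C
Reagents that add atoms: potassium peroxymonosulfate (active component of Oxone), [K+].[O-]S(=O)(=O)OO
Why: In the Shi asymmetric epoxidation the D-fructose-derived dioxirane transfers oxygen to trans-disubstituted alkenes through a spiro transition state to give the (R,R)-oxirane, here the face that is threo to both S carbinols, so C6 and C7 are set by the reagent while the monosubstituted terminal alkene should react much more slowly.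

Step 9
Reactants: 18 epoxy diol
Product: 19 bis(triethylsilyl) ether of 18 (both secondary hydroxyls silylated, stereocentres unchanged)
Conditions: Et3SiCl, imidazole, DMAP (cat.), DMF, 0 °C to rt
Reagents that add atoms: chlorotriethylsilane, CC[Si](Cl)(CC)CC
Why: Silyl ether formation under mild base protects both secondary alcohols without touching the oxirane, and triethylsilyl groups are chosen because they can be removed at the end under nearly neutral fluoride conditions.

Step 10
Reactants: 19 bis(triethylsilyl) ether of 18
Product: 20 (3S)-3-[(triethylsilyl)oxy]-3-{3-[(1S)-1-[(triethylsilyl)oxy]hept-6-en-1-yl]oxiran-2-yl}propan-1-ol (19 without the 4-methoxybenzyl group, trans-oxirane configured as in 18)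
Conditions: DDQ, CH2Cl2/pH 7 phosphate buffer (10:1), 0 °C
Reagents that add atoms: none
Why: Oxidative 4-methoxybenzyl ether cleavage (electron transfer from the anisyl ring, hydride loss and hydrolysis of the oxocarbenium ion) frees only the primary alcohol, since silyl ethers, oxirane and the isolated alkene are inert to buffered DDQ.

Step 11
Reactants: 20 primary alcohol
Product: 21 (3S)-3-[(triethylsilyl)oxy]-3-{3-[(1S)-1-[(triethylsilyl)oxy]hept-6-en-1-yl]oxiran-2-yl}propanal (oxirane as in 18)
Conditions: Dess–Martin periodinane, NaHCO3, CH2Cl2, 0 °C to rt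
Reagents that add atoms: none
Why: Dess–Martin oxidation gives the β-silyloxy aldehyde (C3) under conditions that are neither basic nor strongly acidic, which avoids β-elimination of the silyloxy group; the aldehyde is used at once.

Step 12
Reactants: 21 aldehyde; 6 (2R)-dec-9-en-2-yl [bis(2,2,2-trifluoroethoxy)phosphoryl]acetate
Product: 22 (2R)-dec-9-en-2-yl (2Z,5S,8S)-6,7-epoxy-5,8-bis[(triethylsilyl)oxy]tetradeca-2,13-dienoate (trans-oxirane configured as in 18)
Conditions: 6, KN(SiMe3)2, 18-crown-6, THF, −78 °C; then 21, −78 °C
Reagents that add atoms: none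
Why: In the Still–Gennari variant of the Horner–Wadsworth–Emmons reaction the electron-poor bis(trifluoroethyl) phosphonate and the crown-ether-separated potassium ion make addition irreversible and elimination fast, so the kinetic syn adduct collapses to the Z-C2=C3 enoate while the two fragments are joined.

Step 13
Reactants: 22 diene ester
Product: 23 bis(triethylsilyl) ether of 13,14-didehydro-CIML C (22-membered lactone, E/Z mixture at C13=C14)
Conditions: second-generation Grubbs catalyst RuCl2(=CHPh)(PCy3)(H2IMes) (10 mol%, two portions), 1,4-benzoquinone (20 mol%), CH2Cl2 (1 mM), 40 °C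
Reagents that add atoms: none
Why: The ruthenium benzylidene exchanges onto one terminal vinyl group and the resulting alkylidene undergoes intramolecular [2+2] cycloaddition and cycloreversion (Chauvin mechanism) with the second vinyl group, expelling ethene and forming C13=C14. The closest known reaction type is macrocyclic ring-closing metathesis of α,ω-diene esters to large-ring lactones. The only ring closed is the 22-membered lactone ring, by end-to-end union of the two chain termini through a ruthenacyclobutane, which is feasible because both termini sit on flexible, unsubstituted polymethylene chains. No stereocentre is created, and the E/Z mixture at C13=C14 is irrelevant because the next step saturates this bond. The step needs site selectivity for the two monosubstituted, electron-neutral terminal alkenes over the Z-enoate, and chemoselectivity against oligomerisation and double-bond migration. These are secured because the 1,2-disubstituted, electron-poor enoate could only close strained 11-membered rings, 1 mM dilution favours cyclisation, and benzoquinone suppresses isomerisation by ruthenium hydrides.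

Step 14
Reactants: 23 macrocyclic alkene
Product: 24 bis(triethylsilyl) ether of CIML C
Conditions: RhCl(PPh3)3 (20 mol%), H2 (1 atm), benzene/EtOH (1:1), rt
Reagents that add atoms: none
Why: Homogeneous hydrogenation with Wilkinson's catalyst should reduce the unhindered, electron-neutral macrocyclic C13=C14 alkene faster than the conjugated, electron-poor Z-enoate flanked by the bulky C5 silyloxy group, a selectivity known for macrocyclic metathesis products that carry unsaturated esters, and it leaves oxirane, ester and silyl ethers untouched.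

Step 15
Reactants: 24 bis(triethylsilyl) ether of CIML C
Product: 25 CIML C, (2Z,5S,6R,7R,8S,21R)-6,7-epoxy-5,8-dihydroxydocos-2-en-21-olide
Conditions: HF·pyridine, pyridine, THF, 0 °C to rt; pH 7 buffer work-up
Reagents that add atoms: none
Why: Fluoride-mediated desilylation under pyridine buffering removes both triethylsilyl ethers without base (which could trigger Payne rearrangement or translactonisation of the C5 hydroxyl onto C1) or strong acid (oxirane opening), and no stereocentre is affected.

Compound list
1 | 7-bromohept-1-ene | C=CCCCCCBr | starting material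
2 | (R)-2-methyloxirane | C[C@@H]1CO1 | starting material
3 | hept-6-en-1-ylmagnesium bromide | C=CCCCCC[Mg]Br | intermediate
4 | (2R)-dec-9-en-2-ol | C[C@@H](O)CCCCCCC=C | intermediate
5 | [bis(2,2,2-trifluoroethoxy)phosphoryl]acetic acid | OC(=O)CP(=O)(OCC(F)(F)F)OCC(F)(F)F | starting material
6 | (2R)-dec-9-en-2-yl [bis(2,2,2-trifluoroethoxy)phosphoryl]acetate | C[C@@H](OC(=O)CP(=O)(OCC(F)(F)F)OCC(F)(F)F)CCCCCCC=C | intermediate
7 | furan | c1ccoc1 | starting material
8 | 6-bromohex-1-ene | C=CCCCCBr | starting material
9 | furan-2-yllithium | [Li]c1ccco1 | intermediate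
10 | 2-(hex-5-en-1-yl)furan | C=CCCCCc1ccco1 | intermediate
11 | oxirane | C1CO1 | starting material
12 | [5-(hex-5-en-1-yl)furan-2-yl]lithium | [Li]c1ccc(CCCCC=C)o1 | intermediate
13 | 2-[5-(hex-5-en-1-yl)furan-2-yl]ethan-1-ol | OCCc1ccc(CCCCC=C)o1 | intermediate
14 | 2-(hex-5-en-1-yl)-5-{2-[(4-methoxybenzyl)oxy]ethyl}furan | COc1ccc(COCCc2ccc(CCCCC=C)o2)cc1 | intermediate
15 | (4Z)-1-[(4-methoxybenzyl)oxy]dodeca-4,11-diene-3,6-dione | COc1ccc(COCCC(=O)/C=C\C(=O)CCCCC=C)cc1 | intermediate
16 | (4E)-1-[(4-methoxybenzyl)oxy]dodeca-4,11-diene-3,6-dione | COc1ccc(COCCC(=O)/C=C/C(=O)CCCCC=C)cc1 | intermediate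
17 | (3S,4E,6S)-1-[(4-methoxybenzyl)oxy]dodeca-4,11-diene-3,6-diol | COc1ccc(COCC[C@H](O)/C=C/[C@@H](O)CCCCC=C)cc1 | intermediate
18 | (1S)-1-[(2R,3R)-3-{(1S)-1-hydroxy-3-[(4-methoxybenzyl)oxy]propyl}oxiran-2-yl]hept-6-en-1-ol | COc1ccc(COCC[C@H](O)[C@H]2O[C@@H]2[C@@H](O)CCCCC=C)cc1 | intermediate
19 | bis(triethylsilyl) ether of 18 | COc1ccc(COCC[C@H](O[Si](CC)(CC)CC)[C@H]2O[C@@H]2[C@@H](O[Si](CC)(CC)CC)CCCCC=C)cc1 | intermediate
20 | primary alcohol (19 without the 4-methoxybenzyl group) | OCC[C@H](O[Si](CC)(CC)CC)[C@H]1O[C@@H]1[C@@H](O[Si](CC)(CC)CC)CCCCC=C | intermediate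
21 | aldehyde from 20 (C3 aldehyde) | O=CC[C@H](O[Si](CC)(CC)CC)[C@H]1O[C@@H]1[C@@H](O[Si](CC)(CC)CC)CCCCC=C | intermediate
22 | (2R)-dec-9-en-2-yl (2Z,5S,8S)-6,7-epoxy-5,8-bis[(triethylsilyl)oxy]tetradeca-2,13-dienoate | C[C@@H](OC(=O)/C=C\C[C@H](O[Si](CC)(CC)CC)[C@H]1O[C@@H]1[C@@H](O[Si](CC)(CC)CC)CCCCC=C)CCCCCCC=C | intermediate
23 | bis(triethylsilyl) ether of 13,14-didehydro-CIML C (E/Z mixture) | C[C@@H]1CCCCCCC=CCCCC[C@H](O[Si](CC)(CC)CC)[C@H]2O[C@@H]2[C@@H](O[Si](CC)(CC)CC)C/C=C\C(=O)O1 | intermediate
24 | bis(triethylsilyl) ether of CIML C | C[C@@H]1CCCCCCCCCCCC[C@H](O[Si](CC)(CC)CC)[C@H]2O[C@@H]2[C@@H](O[Si](CC)(CC)CC)C/C=C\C(=O)O1 | intermediate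
25 | CIML C | C[C@@H]1CCCCCCCCCCCC[C@H](O)[C@H]2O[C@@H]2[C@@H](O)C/C=C\C(=O)O1 | target

Total step count: 15. Longest linear sequence: 13 steps (steps 3 to 15, from furan).

Steps most likely to fail

Step 14. The risk is loss of site selectivity between the two disubstituted alkenes: co-reduction or Z-to-E isomerisation of the conjugated C2=C3 bond through reversible rhodium hydride insertion. The fallback keeps the same ring closure but removes the enoate from the hydrogenation; it sets out from alcohol 4 and aldehyde 21 and returns at 24. Alcohol 4 is acylated with bromoacetyl bromide (NaHCO3, MeCN) to (2R)-dec-9-en-2-yl bromoacetate F1, which N,N'-ditosylhydrazine and DBU convert into (2R)-dec-9-en-2-yl diazoacetate F2. SnCl2-catalysed Roskamp homologation of 21 with F2 gives the β-keto ester diene F3, which has no conjugated alkene. The same ring-closing metathesis gives the macrocyclic β-keto lactone alkene F4, and H2 over Pd/C in EtOAc saturates C13=C14 to give the saturated β-keto lactone F5. (E)-Selective enol triflation at C3 (Tf2O, aqueous Me4NOH, hexane) gives the enol triflate F6, and its reduction with retention of geometry (Pd(OAc)2, PPh3, HCO2H, Bu3N, DMF) delivers the Z-enoate 24.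

Step 8. The risk is poor facial discrimination by the dioxirane on a deactivated alkene that bears an oxygenated carbon on each side, or competing oxidation of the terminal alkene. The fallback replaces reagent control by hydroxyl-directed epoxidation followed by inversion; it sets out from enedione 16 and returns at 18. Reduction of 16 with the (S)-oxazaborolidine under the conditions of step 7 gives the enantiomeric (3R,4E,6R)-diol F7. Sharpless epoxidation (Ti(OiPr)4, D-(−)-diisopropyl tartrate, t-BuOOH, 4 Å sieves, CH2Cl2, −20 °C), for which both carbinols have the fast-reacting configuration and only the allylic alkene is touched, gives the erythro,erythro epoxy diol F8 with the (R,R)-oxirane. Double Mitsunobu inversion (4-nitrobenzoic acid, PPh3, DIAD) gives the bis(4-nitrobenzoate) F9 with both carbinol centres inverted, and K2CO3 in MeOH at 0 °C releases 18.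

Step 7. The risk is incomplete catalyst control at two ketones whose flanking groups differ little in size, together with competing conjugate hydride addition to the doubly activated alkene. The fallback is biocatalytic; it sets out from 16 and returns at 17. An (S)-selective NADPH-dependent ketoreductase (alcohol dehydrogenase class), chosen from a screening panel and run with glucose/glucose dehydrogenase cofactor recycling in pH 7 phosphate buffer with DMSO at 30 °C, reduces both carbonyls. The enzyme pocket, not a boron-bound hydride, then controls both carbinol centres, and isolated ketoreductases do not reduce C=C bonds. This fallback makes no compound outside the list.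

Further compounds
F1 | step 14 | (2R)-dec-9-en-2-yl bromoacetate | C[C@@H](OC(=O)CBr)CCCCCCC=C
F2 | step 14 | (2R)-dec-9-en-2-yl diazoacetate | C[C@@H](OC(=O)C=[N+]=[N-])CCCCCCC=C
F3 | step 14 | (2R)-dec-9-en-2-yl (5S,8S)-6,7-epoxy-3-oxo-5,8-bis[(triethylsilyl)oxy]tetradec-13-enoate (oxirane as in 18) | C[C@@H](OC(=O)CC(=O)C[C@H](O[Si](CC)(CC)CC)[C@H]1O[C@@H]1[C@@H](O[Si](CC)(CC)CC)CCCCC=C)CCCCCCC=C
F4 | step 14 | macrocyclic β-keto lactone with C13=C14 (3-oxo-2,3-dihydro analogue of 23) | C[C@@H]1CCCCCCC=CCCCC[C@H](O[Si](CC)(CC)CC)[C@H]2O[C@@H]2[C@@H](O[Si](CC)(CC)CC)CC(=O)CC(=O)O1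
F5 | step 14 | saturated macrocyclic β-keto lactone (3-oxo-2,3-dihydro analogue of 24) | C[C@@H]1CCCCCCCCCCCC[C@H](O[Si](CC)(CC)CC)[C@H]2O[C@@H]2[C@@H](O[Si](CC)(CC)CC)CC(=O)CC(=O)O1
F6 | step 14 | (E)-enol triflate of F5 at C3 (triflate trans to the lactone carbonyl) | C[C@@H]1CCCCCCCCCCCC[C@H](O[Si](CC)(CC)CC)[C@H]2O[C@@H]2[C@@H](O[Si](CC)(CC)CC)C/C(OS(=O)(=O)C(F)(F)F)=C\C(=O)O1
F7 | step 8 | (3R,4E,6R)-1-[(4-methoxybenzyl)oxy]dodeca-4,11-diene-3,6-diol | COc1ccc(COCC[C@@H](O)/C=C/[C@H](O)CCCCC=C)cc1
F8 | step 8 | (1R)-1-[(2R,3R)-3-{(1R)-1-hydroxy-3-[(4-methoxybenzyl)oxy]propyl}oxiran-2-yl]hept-6-en-1-ol | COc1ccc(COCC[C@@H](O)[C@H]2O[C@@H]2[C@H](O)CCCCC=C)cc1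
F9 | step 8 | bis(4-nitrobenzoate) of 18 | COc1ccc(COCC[C@H](OC(=O)c2ccc(cc2)[N+](=O)[O-])[C@H]3O[C@@H]3[C@@H](OC(=O)c4ccc(cc4)[N+](=O)[O-])CCCCC=C)cc1
F0 | step 7 | none | none
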